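The phloroglucinol ring is assembled around the finished side chain. The benzene ring is disconnected at the bond between the alkyl-bearing carbon and one neighbouring oxygenated carbon, and at the bond between the other oxygenated neighbour and a ring CH. One thermal operation, a cyclobutenone–siloxyalkyne benzannulation, forms both bonds and closes the carbocycle, delivering three differentiated oxygens (one free phenol, two silyl ethers). The feature exploited is the ring carbon bearing the C10 chain, flanked by two O-substituted carbons of the 1,3,5-trioxygenated benzene. The precursor is an (S)-configured alkyl siloxyalkyne, made from geraniol by Sharpless epoxidation, with its tertiary alcohol masked as a triethylsilyl ether; its partner is 3-(triisopropylsilyloxy)cyclobutenone.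

Key step: step 9

Remark: the sp3 ring carbons of 16 and 22 form without stereocontrol, which is immaterial because both are lost on aromatisation; 13 is written as the diketone but is expected to react as its enol.

Step 1
Reactants: 1 geraniol
Product: 2 [(2S,3S)-3-methyl-3-(4-methylpent-3-en-1-yl)oxiran-2-yl]methanol ((2S,3S)-2,3-epoxygeraniol)
Conditions: Ti(OiPr)4 (5 mol %), L-(+)-diethyl tartrate (6 mol %), t-BuOOH, 4 Å MS, CH2Cl2, −20 °C
Reagents that add atoms: tert-butyl hydroperoxide, CC(C)(C)OO
Why: Sharpless asymmetric epoxidation, in which the titanium–tartrate catalyst binds the allylic hydroxyl and, with the L-(+)-tartrate, delivers oxygen to the face of the 2,3-alkene that gives the (2S,3S)-epoxide, so both new stereocentres are set by the catalyst while the remote alkene, lacking a directing hydroxyl, is left alone.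

Step 2
Reactants: 2 (2S,3S)-2,3-epoxygeraniol
Product: 3 (3S)-3,7-dimethyloct-6-ene-1,3-diol
Conditions: NaAlH2(OCH2CH2OCH3)2, THF, 0 °C → rt; aq. KNaC4H4O6 work-up
Reagents that add atoms: none
Why: Hydroxyl-directed reductive opening of a 2,3-epoxy alcohol, in which the aluminium alkoxide delivers hydride intramolecularly to C2 and cleaves the C2–O bond, so the C3–O bond and the (S) configuration of the tertiary carbinol are kept and the C2 stereocentre is erased.

Step 3
Reactants: 3 (3S)-3,7-dimethyloct-6-ene-1,3-diol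
Product: 4 (3S)-3-hydroxy-3,7-dimethyloct-6-en-1-yl 4-methylbenzenesulfonate
Conditions: TsCl, Et3N, DMAP (cat.), CH2Cl2, 0 °C
Reagents that add atoms: 4-toluenesulfonyl chloride, Cc1ccc(cc1)S(Cl)(=O)=O
Why: Chemoselective sulfonate ester formation, since the primary hydroxyl is sulfonylated far faster than the hindered tertiary one and no electrophilic halogen is present that could engage the alkene and the free tertiary alcohol in haloetherification.

Step 4
Reactants: 4 (3S)-3-hydroxy-3,7-dimethyloct-6-en-1-yl 4-methylbenzenesulfonate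
Product: 5 (3S)-3,7-dimethyl-3-(triethylsilyloxy)oct-6-en-1-yl 4-methylbenzenesulfonate
Conditions: Et3SiOTf, 2,6-lutidine, CH2Cl2, −78 → 0 °C
Reagents that add atoms: triethylsilyl trifluoromethanesulfonate, CC[Si](CC)(CC)OS(=O)(=O)C(F)(F)F
Why: Silyl ether formation with a silyl triflate and a hindered pyridine base, the standard protection of a tertiary alcohol, which also removes the alkoxide that would otherwise close an oxetane in the next, strongly basic step.

Step 5
Reactants: 5 (3S)-3,7-dimethyl-3-(triethylsilyloxy)oct-6-en-1-yl 4-methylbenzenesulfonate, 6 lithium acetylide–ethylenediamine complex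
Product: 7 triethyl{[(5S)-5,9-dimethyldec-8-en-1-yn-5-yl]oxy}silane
Conditions: LiC≡CH·H2NCH2CH2NH2, DMSO, rt
Reagents that add atoms: lithium acetylide–ethylenediamine complex (6), [Li+].[C-]#C.NCCN
Why: SN2 alkylation of an acetylide, in which the primary sulfonate with an unbranched β-carbon is displaced in a dipolar aprotic solvent and the chain gains the two alkyne carbons without touching the stereocentre.

Step 6
Reactants: 7 triethyl{[(5S)-5,9-dimethyldec-8-en-1-yn-5-yl]oxy}silane, 8 triisopropylsilyl trifluoromethanesulfonate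
Product: 11 triisopropyl{[(5S)-5,9-dimethyl-5-(triethylsilyloxy)dec-8-en-1-yn-1-yl]oxy}silane, via lithium alkynide 9 (not isolated), via lithium ynolate 10 (not isolated)
Conditions: n-BuLi, THF, −78 °C; t-BuOOLi (from t-BuOOH, LiN(SiMe3)2), −78 → 0 °C; then i-Pr3SiOTf, −78 °C → rt
Reagents that add atoms: tert-butyl hydroperoxide, CC(C)(C)OO; triisopropylsilyl trifluoromethanesulfonate (8), CC(C)[Si](OS(=O)(=O)C(F)(F)F)(C(C)C)C(C)C
Why: Electrophilic oxygenation of a lithium alkynide followed by O-silylation, in which the peroxide anion transfers oxygen to 9 with loss of tert-butoxide to give ynolate 10 and the bulky silyl triflate then reacts at oxygen, while the silyl ether and the isolated alkene are inert to the peroxide anion.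

Step 7
Reactants: 12 3-ethoxycyclobut-2-en-1-one
Product: 13 cyclobutane-1,3-dione (enol form: 3-hydroxycyclobut-2-en-1-one)
Conditions: 1 M aq. HCl, 0 °C → rt; freeze-dry, use crude
Reagents that add atoms: water, O
Why: Acid hydrolysis of a vinylogous ester, in which water adds in conjugate fashion and ethanol is lost, the sensitive dione being carried forward at once without purification.

Step 8
Reactants: 13 cyclobutane-1,3-dione, 8 triisopropylsilyl trifluoromethanesulfonate
Product: 14 3-(triisopropylsilyloxy)cyclobut-2-en-1-one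
Conditions: i-Pr3SiOTf, Et3N, CH2Cl2, −78 → 0 °C
Reagents that add atoms: triisopropylsilyl trifluoromethanesulfonate (8), CC(C)[Si](OS(=O)(=O)C(F)(F)F)(C(C)C)C(C)C
Why: O-silylation of a 1,3-diketone enol, which can give only one product from the symmetric dione, the bulky triisopropylsilyl group being chosen so that the vinylogous silyl ester should survive isolation.

Step 9
Reactants: 11 triisopropyl{[(5S)-5,9-dimethyl-5-(triethylsilyloxy)dec-8-en-1-yn-1-yl]oxy}silane, 14 3-(triisopropylsilyloxy)cyclobut-2-en-1-one
Product: 19 2-[(3S)-3,7-dimethyl-3-(triethylsilyloxy)oct-6-en-1-yl]-3,5-bis(triisopropylsilyloxy)phenol, via vinylketene 15 (not isolated), via vinylcyclobutenone 16 (not isolated), via dienylketene 17 (not isolated), via cyclohexadienone 18 (not isolated)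
Conditions: PhMe, 80 → 110 °C, slow addition of 14 to 11 (slight excess), Ar
Reagents that add atoms: none
Why: Heating opens 14 by a four-electron electrocyclic ring opening to vinylketene 15, whose ketene carbon is attacked by the nucleophilic alkyl-bearing carbon of siloxyalkyne 11 in a regioselective [2+2] cycloaddition that gives vinylcyclobutenone 16. A second four-electron ring opening gives dienylketene 17, and a thermal six-electron disrotatory electrocyclisation joins the ketene carbon to the terminal methylene and so closes the only new ring, the six-membered carbocycle of dienone 18, which tautomerises to phenol 19. The closest known reaction is the Danheiser benzannulation of alkyl- and aryl-substituted cyclobutenones with triisopropylsiloxyalkynes; the 3-silyloxy group on the ketene precursor is the untested element, although a cyclobutenone of the same kind (16) is opened in the second stage of every such annulation. No stereocentre is formed, since the ring CH of 16 is lost on aromatisation, and the existing carbinol centre is remote from all bond changes. The selectivity required is regiochemical and is secured by the polarisation of the ynol silyl ether, which puts the side chain on the carbon between the new hydroxyl carbon and the alkyne-derived silyloxy carbon, while the cyclobutenone oxygen ends up meta to both. Slow addition of 14 keeps the ketene concentration low, which should suppress its dimerisation and its acylation of the product phenol, and the triethylsilyl ether prevents the tertiary alcohol from trapping the ketene.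

Step 10
Reactants: 19 2-[(3S)-3,7-dimethyl-3-(triethylsilyloxy)oct-6-en-1-yl]-3,5-bis(triisopropylsilyloxy)phenol, 20 isobutyryl chloride
Product: 21 2-[(3S)-3,7-dimethyl-3-(triethylsilyloxy)oct-6-en-1-yl]-3,5-bis(triisopropylsilyloxy)phenyl 2-methylpropanoate
Conditions: i-PrCOCl, Et3N, DMAP (cat.), CH2Cl2, 0 °C → rt
Reagents that add atoms: isobutyryl chloride (20), CC(C)C(Cl)=O
Why: Esterification of the only free phenol with an acid chloride under nucleophilic catalysis, the three silyl ethers being inert to these conditions.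

Step 11
Reactants: 21 2-[(3S)-3,7-dimethyl-3-(triethylsilyloxy)oct-6-en-1-yl]-3,5-bis(triisopropylsilyloxy)phenyl 2-methylpropanoate
Product: 23 1-{3-[(3S)-3,7-dimethyl-3-(triethylsilyloxy)oct-6-en-1-yl]-2-hydroxy-4,6-bis(triisopropylsilyloxy)phenyl}-2-methylpropan-1-one, via acylcyclohexadienone 22 (not isolated)
Conditions: hν (254 nm), degassed cyclohexane, rt
Reagents that add atoms: none
Why: Photo-Fries rearrangement, in which excitation of the aryl ester cleaves the O–acyl bond to a caged phenoxyl/acyl radical pair that recombines at the free ortho carbon to give dienone 22 and, after tautomerisation, the hydrogen-bonded and therefore photostable ortho-hydroxy ketone; recombination at the para CH would be harmless, because that isomer converges on the same target in step 12 once desilylation makes the two ring CH positions equivalent.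

Step 12
Reactants: 23 1-{3-[(3S)-3,7-dimethyl-3-(triethylsilyloxy)oct-6-en-1-yl]-2-hydroxy-4,6-bis(triisopropylsilyloxy)phenyl}-2-methylpropan-1-one
Product: 24 1-{3-[(3S)-3-hydroxy-3,7-dimethyloct-6-en-1-yl]-2,4,6-trihydroxyphenyl}-2-methylpropan-1-one (target)
Conditions: Bu4NF, AcOH, THF, 0 °C → rt, Ar
Reagents that add atoms: none
Why: Fluoride-induced desilylation, which cleaves the two aryl silyl ethers quickly and the tertiary triethylsilyl ether more slowly, the acetic acid buffer keeping the air-sensitive acylphloroglucinol protonated and the absence of strong acid avoiding cyclisation of the tertiary alcohol onto a ring oxygen.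

Compound list

1 | geraniol, (2E)-3,7-dimethylocta-2,6-dien-1-ol | CC(C)=CCC/C(C)=C/CO | starting material
2 | [(2S,3S)-3-methyl-3-(4-methylpent-3-en-1-yl)oxiran-2-yl]methanol | CC(C)=CCC[C@]1(C)O[C@H]1CO | intermediate
3 | (3S)-3,7-dimethyloct-6-ene-1,3-diol | CC(C)=CCC[C@](C)(O)CCO | intermediate
4 | (3S)-3-hydroxy-3,7-dimethyloct-6-en-1-yl 4-methylbenzenesulfonate | CC(C)=CCC[C@](C)(O)CCOS(=O)(=O)c1ccc(C)cc1 | intermediate
5 | (3S)-3,7-dimethyl-3-(triethylsilyloxy)oct-6-en-1-yl 4-methylbenzenesulfonate | CC(C)=CCC[C@](C)(O[Si](CC)(CC)CC)CCOS(=O)(=O)c1ccc(C)cc1 | intermediate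
6 | lithium acetylide–ethylenediamine complex | [Li+].[C-]#C.NCCN | starting material
7 | triethyl{[(5S)-5,9-dimethyldec-8-en-1-yn-5-yl]oxy}silane | CC(C)=CCC[C@](C)(O[Si](CC)(CC)CC)CCC#C | intermediate
8 | triisopropylsilyl trifluoromethanesulfonate | CC(C)[Si](OS(=O)(=O)C(F)(F)F)(C(C)C)C(C)C | starting material
9 | lithium (5S)-5,9-dimethyl-5-(triethylsilyloxy)dec-8-en-1-yn-1-ide | CC(C)=CCC[C@](C)(O[Si](CC)(CC)CC)CCC#[C-].[Li+] | intermediate (not isolated)
10 | lithium (5S)-5,9-dimethyl-5-(triethylsilyloxy)dec-8-en-1-yn-1-olate | CC(C)=CCC[C@](C)(O[Si](CC)(CC)CC)CCC#C[O-].[Li+] | intermediate (not isolated)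
11 | triisopropyl{[(5S)-5,9-dimethyl-5-(triethylsilyloxy)dec-8-en-1-yn-1-yl]oxy}silane | CC(C)=CCC[C@](C)(O[Si](CC)(CC)CC)CCC#CO[Si](C(C)C)(C(C)C)C(C)C | intermediate
12 | 3-ethoxycyclobut-2-en-1-one | CCOC1=CC(=O)C1 | starting material
13 | cyclobutane-1,3-dione | O=C1CC(=O)C1 | intermediate
14 | 3-(triisopropylsilyloxy)cyclobut-2-en-1-one | CC(C)[Si](OC1=CC(=O)C1)(C(C)C)C(C)C | intermediate
15 | 3-(triisopropylsilyloxy)buta-1,3-dien-1-one | C=C(O[Si](C(C)C)(C(C)C)C(C)C)C=C=O | intermediate (not isolated)
16 | 2-[(3S)-3,7-dimethyl-3-(triethylsilyloxy)oct-6-en-1-yl]-3-(triisopropylsilyloxy)-4-[1-(triisopropylsilyloxy)ethenyl]cyclobut-2-en-1-one (either configuration at C4) | CC(C)=CCC[C@](C)(O[Si](CC)(CC)CC)CCC1=C(O[Si](C(C)C)(C(C)C)C(C)C)C(C(=C)O[Si](C(C)C)(C(C)C)C(C)C)C1=O | intermediate (not isolated)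
17 | (3E)-2-[(3S)-3,7-dimethyl-3-(triethylsilyloxy)oct-6-en-1-yl]-3,5-bis(triisopropylsilyloxy)hexa-1,3,5-trien-1-one (ketene and vinyl groups cis across the central double bond) | CC(C)=CCC[C@](C)(O[Si](CC)(CC)CC)CCC(=C=O)/C(O[Si](C(C)C)(C(C)C)C(C)C)=C\C(=C)O[Si](C(C)C)(C(C)C)C(C)C | intermediate (not isolated)
18 | 2-[(3S)-3,7-dimethyl-3-(triethylsilyloxy)oct-6-en-1-yl]-3,5-bis(triisopropylsilyloxy)cyclohexa-2,4-dien-1-one | CC(C)=CCC[C@](C)(O[Si](CC)(CC)CC)CCC1=C(O[Si](C(C)C)(C(C)C)C(C)C)C=C(O[Si](C(C)C)(C(C)C)C(C)C)CC1=O | intermediate (not isolated)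
19 | 2-[(3S)-3,7-dimethyl-3-(triethylsilyloxy)oct-6-en-1-yl]-3,5-bis(triisopropylsilyloxy)phenol | CC(C)=CCC[C@](C)(O[Si](CC)(CC)CC)CCc1c(O)cc(O[Si](C(C)C)(C(C)C)C(C)C)cc1O[Si](C(C)C)(C(C)C)C(C)C | intermediate
20 | isobutyryl chloride | CC(C)C(Cl)=O | starting material
21 | 2-[(3S)-3,7-dimethyl-3-(triethylsilyloxy)oct-6-en-1-yl]-3,5-bis(triisopropylsilyloxy)phenyl 2-methylpropanoate | CC(C)=CCC[C@](C)(O[Si](CC)(CC)CC)CCc1c(OC(=O)C(C)C)cc(O[Si](C(C)C)(C(C)C)C(C)C)cc1O[Si](C(C)C)(C(C)C)C(C)C | intermediate
22 | 2-[(3S)-3,7-dimethyl-3-(triethylsilyloxy)oct-6-en-1-yl]-6-(2-methylpropanoyl)-3,5-bis(triisopropylsilyloxy)cyclohexa-2,4-dien-1-one (either configuration at C6) | CC(C)=CCC[C@](C)(O[Si](CC)(CC)CC)CCC1=C(O[Si](C(C)C)(C(C)C)C(C)C)C=C(O[Si](C(C)C)(C(C)C)C(C)C)C(C(=O)C(C)C)C1=O | intermediate (not isolated)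
23 | 1-{3-[(3S)-3,7-dimethyl-3-(triethylsilyloxy)oct-6-en-1-yl]-2-hydroxy-4,6-bis(triisopropylsilyloxy)phenyl}-2-methylpropan-1-one | CC(C)=CCC[C@](C)(O[Si](CC)(CC)CC)CCc1c(O)c(C(=O)C(C)C)c(O[Si](C(C)C)(C(C)C)C(C)C)cc1O[Si](C(C)C)(C(C)C)C(C)C | intermediate
24 | 1-{3-[(3S)-3-hydroxy-3,7-dimethyloct-6-en-1-yl]-2,4,6-trihydroxyphenyl}-2-methylpropan-1-one | CC(C)=CCC[C@](C)(O)CCc1c(O)cc(O)c(C(=O)C(C)C)c1O | target

Total step count: 12.
Longest linear sequence: 10 steps (geraniol 1 to target 24 through steps 1–6 and 9–12); the cyclobutenone branch (steps 7–8) joins at step 9.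

Steps most likely to fail

1. Step 9 (benzannulation). Ring opening of the donor-stabilised cyclobutenone may lag behind thermal isomerisation of the siloxyalkyne to a silylketene. Alternatively the vinylketene may be consumed by self-condensation or by acylating the product phenol before it adds to the alkyne. The fallback abandons ring construction, attaches the chain to a preformed phloroglucinol ring, sets out from 5 and rejoins the route at 24.
   - Tosylate 5 would be converted with NaI in acetone into the iodide triethyl{[(3S)-1-iodo-3,7-dimethyloct-6-en-3-yl]oxy}silane F1.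
   - The known acetal 1,3,5-tris(methoxymethoxy)benzene F2 (from phloroglucinol, chloromethyl methyl ether and i-Pr2NEt) would be lithiated with n-BuLi in THF at 0 °C at a carbon flanked by two acetal oxygens, giving [2,4,6-tris(methoxymethoxy)phenyl]lithium F3.
   - Alkylation of F3 with F1 in THF/DMPU would give triethyl{[(3S)-3,7-dimethyl-1-[2,4,6-tris(methoxymethoxy)phenyl]oct-6-en-3-yl]oxy}silane F4.
   - A second directed lithiation would give {3-[(3S)-3,7-dimethyl-3-(triethylsilyloxy)oct-6-en-1-yl]-2,4,6-tris(methoxymethoxy)phenyl}lithium F5, and acylation with N-methoxy-N-methylisobutyramide would give the ketone 1-{3-[(3S)-3,7-dimethyl-3-(triethylsilyloxy)oct-6-en-1-yl]-2,4,6-tris(methoxymethoxy)phenyl}-2-methylpropan-1-one F6.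
   - Brief treatment with dilute HCl in methanol at 0 °C to room temperature would remove the three acetals and the silyl ether to give 24. Its weak point is this acidic deprotection in the presence of the tertiary alcohol, so it would be kept cold and short.

2. Step 11 (photo-Fries shift). The acyl radical may escape the solvent cage, which returns phenol 19; recombination at the alkyl-bearing ortho carbon is unproductive; and the product absorbs the light and slows conversion. The fallback replaces the radical O-to-C acyl shift by polar, magnesium-templated C–C bond formation, sets out from 19 and rejoins at 23.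
   - Phenol 19 would be formylated at its only free ortho carbon with MgCl2, Et3N and paraformaldehyde in THF at reflux (Casnati–Skattebøl formylation) to give 3-[(3S)-3,7-dimethyl-3-(triethylsilyloxy)oct-6-en-1-yl]-2-hydroxy-4,6-bis(triisopropylsilyloxy)benzaldehyde F7.
   - Addition of excess i-PrMgCl in THF at −78 °C would give the carbinol 2-[(3S)-3,7-dimethyl-3-(triethylsilyloxy)oct-6-en-1-yl]-6-(1-hydroxy-2-methylpropyl)-3,5-bis(triisopropylsilyloxy)phenol F8 as a mixture of epimers.
   - F8 would be oxidised without purification with MnO2 in CH2Cl2 to 23.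

3. Step 6 (ynolate formation and silylation). Oxygen transfer from the peroxide to the alkynide may be incomplete, so that residual alkynide is silylated at carbon, and the ynolate may be lost through ketene chemistry on warming. The fallback makes the same ynolate by ester homologation instead of alkyne oxidation, sets out from 5 and rejoins at 10.
   - Tosylate 5 would be converted with LiBr in acetone into triethyl{[(3S)-1-bromo-3,7-dimethyloct-6-en-3-yl]oxy}silane F9.
   - Magnesium in THF would give the Grignard reagent bromo[(3S)-3,7-dimethyl-3-(triethylsilyloxy)oct-6-en-1-yl]magnesium F10.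
   - Inverse addition to ethyl chloroformate at −78 °C would give ethyl (4S)-4,8-dimethyl-4-(triethylsilyloxy)non-7-enoate F11.
   - Under Kowalski ester homologation conditions (LiCHBr2 from CH2Br2 and lithium 2,2,6,6-tetramethylpiperidide, then LiN(SiMe3)2 and n-BuLi, −78 °C to room temperature), F11 would pass through lithium (5S)-1,1-dibromo-5,9-dimethyl-5-(triethylsilyloxy)deca-1,8-dien-2-olate F12, which rearranges after bromine–lithium exchange to ynolate 10.
   - Ynolate 10 would be silylated with 8 as in step 6 to give 11.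

Further compounds
F1 | step 9 | triethyl{[(3S)-1-iodo-3,7-dimethyloct-6-en-3-yl]oxy}silane | CC(C)=CCC[C@](C)(O[Si](CC)(CC)CC)CCI
F2 | step 9 | 1,3,5-tris(methoxymethoxy)benzene | COCOc1cc(OCOC)cc(OCOC)c1
F3 | step 9 | [2,4,6-tris(methoxymethoxy)phenyl]lithium | [Li]c1c(OCOC)cc(OCOC)cc1OCOC
F4 | step 9 | triethyl{[(3S)-3,7-dimethyl-1-[2,4,6-tris(methoxymethoxy)phenyl]oct-6-en-3-yl]oxy}silane | CC(C)=CCC[C@](C)(O[Si](CC)(CC)CC)CCc1c(OCOC)cc(OCOC)cc1OCOC
F5 | step 9 | {3-[(3S)-3,7-dimethyl-3-(triethylsilyloxy)oct-6-en-1-yl]-2,4,6-tris(methoxymethoxy)phenyl}lithium | CC(C)=CCC[C@](C)(O[Si](CC)(CC)CC)CCc1c(OCOC)cc(OCOC)c([Li])c1OCOC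
F6 | step 9 | 1-{3-[(3S)-3,7-dimethyl-3-(triethylsilyloxy)oct-6-en-1-yl]-2,4,6-tris(methoxymethoxy)phenyl}-2-methylpropan-1-one | CC(C)=CCC[C@](C)(O[Si](CC)(CC)CC)CCc1c(OCOC)cc(OCOC)c(C(=O)C(C)C)c1OCOC
F7 | step 11 | 3-[(3S)-3,7-dimethyl-3-(triethylsilyloxy)oct-6-en-1-yl]-2-hydroxy-4,6-bis(triisopropylsilyloxy)benzaldehyde | CC(C)=CCC[C@](C)(O[Si](CC)(CC)CC)CCc1c(O)c(C=O)c(O[Si](C(C)C)(C(C)C)C(C)C)cc1O[Si](C(C)C)(C(C)C)C(C)C
F8 | step 11 | 2-[(3S)-3,7-dimethyl-3-(triethylsilyloxy)oct-6-en-1-yl]-6-(1-hydroxy-2-methylpropyl)-3,5-bis(triisopropylsilyloxy)phenol (either configuration at the new carbinol carbon) | CC(C)=CCC[C@](C)(O[Si](CC)(CC)CC)CCc1c(O)c(C(O)C(C)C)c(O[Si](C(C)C)(C(C)C)C(C)C)cc1O[Si](C(C)C)(C(C)C)C(C)C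
F9 | step 6 | triethyl{[(3S)-1-bromo-3,7-dimethyloct-6-en-3-yl]oxy}silane | CC(C)=CCC[C@](C)(O[Si](CC)(CC)CC)CCBr
F10 | step 6 | bromo[(3S)-3,7-dimethyl-3-(triethylsilyloxy)oct-6-en-1-yl]magnesium | CC(C)=CCC[C@](C)(O[Si](CC)(CC)CC)CC[Mg]Br
F11 | step 6 | ethyl (4S)-4,8-dimethyl-4-(triethylsilyloxy)non-7-enoate | CC(C)=CCC[C@](C)(O[Si](CC)(CC)CC)CCC(=O)OCC
F12 | step 6 | lithium (5S)-1,1-dibromo-5,9-dimethyl-5-(triethylsilyloxy)deca-1,8-dien-2-olate | CC(C)=CCC[C@](C)(O[Si](CC)(CC)CC)CCC([O-])=C(Br)Br.[Li+]
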